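**Plan**

- Cuts, in retrosynthetic order: the three O-benzyl bonds (5-O, 4'-O, 5''-O); then C2–C3 of flavanone ring C (key), traded for an O–C2 acetal bond so that ring C becomes the temporary dioxine ring of a 2-aryl-4-methylidene-4H-1,3-benzodioxine (C2 at the acetal oxidation level); then the biaryl bond C3'–C8''; then the exocyclic C=CH2 (from a lactone C=O) and the two acetal C–O bonds (ring A acid plus ring B aldehyde).
- Forward: apigenin gives the 8-iodoflavone (rings D, F, E) in three steps. 2,4,6-Trihydroxybenzoic acid and 4-(benzyloxy)-3-bromobenzaldehyde are condensed to a benzodioxinone, which is O-methylated, O-benzylated, methylenated and joined to the iodoflavone by one-pot borylation/Suzuki coupling. The enol acetal is then rearranged into ring C and the benzyl groups are removed.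
- Enabling feature: ring C holds a β-aryloxy ketone, O1–C2–C3–C4(=O), and C2 is benzylic to ring B, whose 4'-oxygen is para to C2. Moving C2 from the enol oxygen on C4 to the enol carbon C3 is therefore a 1,3-O-to-C shift through an oxocarbenium ion at C2 that the 4'-oxygen stabilises (Petasis–Ferrier retron).
- Stereochemistry: C2 is the only stereocentre. The acetal carbon is carried racemic and converted into (2S) in the key step under control of a chiral phosphate counter-anion. No basic step follows, so the flavanone cannot racemise by ring opening.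

Key step: step 10

Remark: the C3'–C8'' biaryl axis is assumed to rotate freely at ambient temperature, so C2 is the only stereogenic element. Rings A, C, B belong to the flavanone; rings D, F, E and double-primed positions to the flavone; in the benzodioxine intermediates the hetero ring is O1, C2, O3, C4. Compounds 9 to 15 are racemic at the acetal carbon.

Step 1
Reactants: 1 apigenin [5,7-dihydroxy-2-(4-hydroxyphenyl)-4H-chromen-4-one]
Product: 2 5-hydroxy-7-methoxy-2-(4-methoxyphenyl)-4H-chromen-4-one
Conditions: MeI (2.2 equiv), K2CO3 (2.2 equiv), acetone, 50 °C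
Reagents that add atoms: iodomethane, CI
Why: Williamson ether synthesis in which the free 7- and 4'-hydroxyls react, whereas the 5-hydroxyl is chelated to the C4 carbonyl and should stay untouched with a stoichiometric amount of reagent.

Step 2
Reactants: 2 5-hydroxy-7-methoxy-2-(4-methoxyphenyl)-4H-chromen-4-one
Product: 3 5-(benzyloxy)-7-methoxy-2-(4-methoxyphenyl)-4H-chromen-4-one
Conditions: BnBr (1.5 equiv), K2CO3 (3 equiv), DMF, 80 °C
Reagents that add atoms: benzyl bromide, BrCc1ccccc1
Why: Williamson etherification of the only remaining hydroxyl, whose chelation is overcome by heat in a dipolar aprotic solvent; the benzyl ether is needed to steer the next iodination to C8.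

Step 3
Reactants: 3 5-(benzyloxy)-7-methoxy-2-(4-methoxyphenyl)-4H-chromen-4-one
Product: 4 5-(benzyloxy)-8-iodo-7-methoxy-2-(4-methoxyphenyl)-4H-chromen-4-one
Conditions: N-iodosuccinimide (1.05 equiv), CF3CO2H (0.3 equiv), MeCN, 0 °C to rt, dark
Reagents that add atoms: N-iodosuccinimide, O=C1CCC(=O)N1I
Why: Electrophilic aromatic iodination, which in 5,7-dialkoxyflavones goes to C8 (para to the 5-alkoxy group, less hindered than C6 between two alkoxy groups), while ring E is deactivated by conjugation with the pyranone.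

Step 4
Reactants: 5 3-bromo-4-hydroxybenzaldehyde
Product: 6 4-(benzyloxy)-3-bromobenzaldehyde
Conditions: BnBr (1.1 equiv), K2CO3 (1.5 equiv), DMF, rt
Reagents that add atoms: benzyl bromide, BrCc1ccccc1
Why: Williamson etherification of an acidic para-formyl phenol; the benzyl ether later serves as the para donor that stabilises the oxocarbenium ion at C2.

Step 5
Reactants: 7 2,4,6-trihydroxybenzoic acid, 6 4-(benzyloxy)-3-bromobenzaldehyde
Product: 10 2-[4-(benzyloxy)-3-bromophenyl]-5,7-dihydroxy-4H-1,3-benzodioxin-4-one (racemic), via persilylated acid 8 (not isolated), via bis(trimethylsilyl) dioxinone 9 (not isolated)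
Conditions: (Me3Si)2NH (2.2 equiv), Me3SiCl (cat.), CH2Cl2, 40 °C, then evaporation; 6, Me3SiOTf (0.2 equiv), CH2Cl2, −78 to −30 °C; aqueous citric acid, THF, 0 °C
Reagents that add atoms: none
Why: Silyl-transfer acetalisation as used in Petasis–Ferrier union sequences, in which the Me3SiOTf-activated aldehyde is taken up by the silyl ester and one ortho silyl ether oxygen with loss of (Me3Si)2O; the acid is symmetric so either ortho oxygen gives the same ring, low temperature and the absence of free phenols should hold back Friedel–Crafts attack and decarboxylation, and the racemic acetal centre is harmless because step 10 erases it.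

Step 6
Reactants: 10 2-[4-(benzyloxy)-3-bromophenyl]-5,7-dihydroxy-4H-1,3-benzodioxin-4-one (racemic)
Product: 11 2-[4-(benzyloxy)-3-bromophenyl]-5-hydroxy-7-methoxy-4H-1,3-benzodioxin-4-one (racemic)
Conditions: MeOH (1.1 equiv), PPh3 (1.2 equiv), DIAD (1.2 equiv), THF, 0 °C to rt
Reagents that add atoms: methanol, CO
Why: Mitsunobu etherification under neutral conditions, selective for the free 7-hydroxyl para to the lactone carbonyl over the chelated 5-hydroxyl, as is usual for 5,7-dihydroxybenzodioxinones.

Step 7
Reactants: 11 2-[4-(benzyloxy)-3-bromophenyl]-5-hydroxy-7-methoxy-4H-1,3-benzodioxin-4-one (racemic)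
Product: 12 5-(benzyloxy)-2-[4-(benzyloxy)-3-bromophenyl]-7-methoxy-4H-1,3-benzodioxin-4-one (racemic)
Conditions: BnBr (1.3 equiv), K2CO3 (2 equiv), DMF, 50 °C
Reagents that add atoms: benzyl bromide, BrCc1ccccc1
Why: Williamson etherification of the chelated phenol under anhydrous carbonate conditions that the lactone tolerates; it removes the acidic proton that would consume the titanium reagent and cause a racemic background reaction in step 10.

Step 8
Reactants: 12 5-(benzyloxy)-2-[4-(benzyloxy)-3-bromophenyl]-7-methoxy-4H-1,3-benzodioxin-4-one (racemic)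
Product: 13 5-(benzyloxy)-2-[4-(benzyloxy)-3-bromophenyl]-7-methoxy-4-methylidene-4H-1,3-benzodioxine (racemic)
Conditions: Cp2TiMe2 (2.5 equiv), toluene/THF, 65 °C, dark; filtration through basic alumina
Reagents that add atoms: dimethyltitanocene (Cp2TiMe2), C[Ti](C)(C1C=CC=C1)C1C=CC=C1
Why: Petasis methylenation of a lactone carbonyl through Cp2Ti=CH2 ([2+2] addition and cycloreversion), established for 1,3-dioxan-4-ones, non-basic and compatible with the aryl bromide, the benzyl ethers and the acetal.

Step 9
Reactants: 13 5-(benzyloxy)-2-[4-(benzyloxy)-3-bromophenyl]-7-methoxy-4-methylidene-4H-1,3-benzodioxine (racemic), 4 5-(benzyloxy)-8-iodo-7-methoxy-2-(4-methoxyphenyl)-4H-chromen-4-one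
Product: 15 5-(benzyloxy)-8-{2-(benzyloxy)-5-[5-(benzyloxy)-7-methoxy-4-methylidene-4H-1,3-benzodioxin-2-yl]phenyl}-7-methoxy-2-(4-methoxyphenyl)-4H-chromen-4-one (racemic), via pinacol boronate 14 (not isolated)
Conditions: B2pin2 (1.05 equiv), PdCl2(dppf) (5 mol %), KOAc (3 equiv), 1,4-dioxane, 85 °C; then 4 (0.9 equiv), Pd(OAc)2 (5 mol %), SPhos (10 mol %), K3PO4 (3 equiv, 2 M in water), 85 °C; chromatography on Et3N-treated silica
Reagents that add atoms: none
Why: Miyaura borylation followed in the same flask by Suzuki–Miyaura coupling in the polarity (ring B boronate plus 8-iodoflavone) that has close precedent for 3',8''-biflavones; the basic medium preserves the acid-labile enol acetal, and the coupling is placed before any stereocentre exists and after the titanium step, so the flavone carbonyl never meets Cp2TiMe2.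

Step 10
Reactants: 15 5-(benzyloxy)-8-{2-(benzyloxy)-5-[5-(benzyloxy)-7-methoxy-4-methylidene-4H-1,3-benzodioxin-2-yl]phenyl}-7-methoxy-2-(4-methoxyphenyl)-4H-chromen-4-one (racemic)
Product: 16 (2S)-5-(benzyloxy)-2-{4-(benzyloxy)-3-[5-(benzyloxy)-7-methoxy-2-(4-methoxyphenyl)-4-oxo-4H-chromen-8-yl]phenyl}-7-methoxy-2,3-dihydro-4H-chromen-4-one
Conditions: 3,3'-bis(2,4,6-triisopropylphenyl)-1,1'-binaphthyl-2,2'-diyl hydrogen phosphate (C50H57O4P, 10 mol %; catalyst enantiomer chosen for the 2S configuration of 16), 5 Å molecular sieves, toluene (0.01 M), −20 to 0 °C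
Reagents that add atoms: none
Why: Proposed new method: the chiral phosphoric acid protonates the enol ether of 15, the O3–C2 bond ionises to an (E)-configured O-aryl oxocarbenium ion at C2 that is stabilised by the para-benzyloxy group of ring B, and the ring A enol released in the same event, still hydrogen-bonded to the phosphate, adds through its methylene carbon to C2 and returns the proton to the catalyst, so that the O3–C2 acetal bond is exchanged for the C3–C2 bond with catalyst turnover. The closest known reaction types are the Me2AlCl-promoted Petasis–Ferrier rearrangement of 4-methylidene-1,3-dioxanes to tetrahydropyran-4-ones and the chiral-phosphoric-acid-catalysed aza-Petasis–Ferrier rearrangement of hemiaminal vinyl ethers; an O-aryl oxocarbenium ion, a benzo-fused enol acetal and enantiocontrol in the oxygen series are the untested elements. Ring C closes in a 6-(enolendo)-endo-trig mode through a chair-like ion-pair transition state with the ring B aryl group pseudo-equatorial. The C2 stereocentre is controlled by the chiral phosphate counter-anion alone, because ionisation erases the racemic acetal centre and both enantiomers of 15 converge on one ion pair; addition to the Si face of C2 gives (2S), and the step is written for the catalyst enantiomer that favours this face. The step needs carbon over oxygen recombination, secured because return at oxygen only regenerates 15 whereas C–C bond formation gives the ketone irreversibly, and cleavage at O3 and not at O1, secured because protonation of the enol ether at oxygen or at the methylene carbon leads to O3–C2 cleavage whereas cleavage at O1 would leave a poorly stabilised O-vinyl oxocarbenium ion and is reversible. Water and intermolecular Friedel–Crafts capture by the electron-rich rings A and D are excluded by molecular sieves, high dilution and a non-polar solvent that keeps the ion pair in contact.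

Step 11
Reactants: 16 (2S)-5-(benzyloxy)-2-{4-(benzyloxy)-3-[5-(benzyloxy)-7-methoxy-2-(4-methoxyphenyl)-4-oxo-4H-chromen-8-yl]phenyl}-7-methoxy-2,3-dihydro-4H-chromen-4-one
Product: 17 (2S)-5-hydroxy-2-{4-hydroxy-3-[5-hydroxy-7-methoxy-2-(4-methoxyphenyl)-4-oxo-4H-chromen-8-yl]phenyl}-7-methoxy-2,3-dihydro-4H-chromen-4-one
Conditions: H2 (1 atm), 10% Pd/C, EtOAc/THF (1:1), rt, stopped at full debenzylation
Reagents that add atoms: none
Why: Hydrogenolysis of the three aryl benzyl ethers under neutral conditions, which should leave the methyl ethers, the flavone C2''=C3'' bond and the chelated flavanone ketone intact and cannot open ring C by the base-induced retro-oxa-Michael path, so C2 stays (S).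

**Compound list**

1 | apigenin, 5,7-dihydroxy-2-(4-hydroxyphenyl)-4H-chromen-4-one | O=c1cc(-c2ccc(O)cc2)oc2cc(O)cc(O)c12 | starting material
2 | 5-hydroxy-7-methoxy-2-(4-methoxyphenyl)-4H-chromen-4-one | COc1ccc(-c2cc(=O)c3c(O)cc(OC)cc3o2)cc1 | intermediate
3 | 5-(benzyloxy)-7-methoxy-2-(4-methoxyphenyl)-4H-chromen-4-one | COc1ccc(-c2cc(=O)c3c(OCc4ccccc4)cc(OC)cc3o2)cc1 | intermediate
4 | 5-(benzyloxy)-8-iodo-7-methoxy-2-(4-methoxyphenyl)-4H-chromen-4-one | COc1ccc(-c2cc(=O)c3c(OCc4ccccc4)cc(OC)c(I)c3o2)cc1 | intermediate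
5 | 3-bromo-4-hydroxybenzaldehyde | O=Cc1ccc(O)c(Br)c1 | starting material
6 | 4-(benzyloxy)-3-bromobenzaldehyde | O=Cc1ccc(OCc2ccccc2)c(Br)c1 | intermediate
7 | 2,4,6-trihydroxybenzoic acid | O=C(O)c1c(O)cc(O)cc1O | starting material
8 | trimethylsilyl 2,4,6-tris(trimethylsilyloxy)benzoate (persilylated acid, formed in the flask) | C[Si](C)(C)OC(=O)c1c(O[Si](C)(C)C)cc(O[Si](C)(C)C)cc1O[Si](C)(C)C | intermediate
9 | 2-[4-(benzyloxy)-3-bromophenyl]-5,7-bis(trimethylsilyloxy)-4H-1,3-benzodioxin-4-one (racemic, formed in the flask) | O=C1OC(c2ccc(OCc3ccccc3)c(Br)c2)Oc2cc(O[Si](C)(C)C)cc(O[Si](C)(C)C)c12 | intermediate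
10 | 2-[4-(benzyloxy)-3-bromophenyl]-5,7-dihydroxy-4H-1,3-benzodioxin-4-one (racemic) | O=C1OC(c2ccc(OCc3ccccc3)c(Br)c2)Oc2cc(O)cc(O)c12 | intermediate
11 | 2-[4-(benzyloxy)-3-bromophenyl]-5-hydroxy-7-methoxy-4H-1,3-benzodioxin-4-one (racemic) | O=C1OC(c2ccc(OCc3ccccc3)c(Br)c2)Oc2cc(OC)cc(O)c12 | intermediate
12 | 5-(benzyloxy)-2-[4-(benzyloxy)-3-bromophenyl]-7-methoxy-4H-1,3-benzodioxin-4-one (racemic) | O=C1OC(c2ccc(OCc3ccccc3)c(Br)c2)Oc2cc(OC)cc(OCc3ccccc3)c12 | intermediate
13 | 5-(benzyloxy)-2-[4-(benzyloxy)-3-bromophenyl]-7-methoxy-4-methylidene-4H-1,3-benzodioxine (racemic) | C=C1OC(c2ccc(OCc3ccccc3)c(Br)c2)Oc2cc(OC)cc(OCc3ccccc3)c12 | intermediate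
14 | 5-(benzyloxy)-2-[4-(benzyloxy)-3-(4,4,5,5-tetramethyl-1,3,2-dioxaborolan-2-yl)phenyl]-7-methoxy-4-methylidene-4H-1,3-benzodioxine (racemic pinacol boronate, formed in the flask) | C=C1OC(c2ccc(OCc3ccccc3)c(B3OC(C)(C)C(C)(C)O3)c2)Oc2cc(OC)cc(OCc3ccccc3)c12 | intermediate
15 | 5-(benzyloxy)-8-{2-(benzyloxy)-5-[5-(benzyloxy)-7-methoxy-4-methylidene-4H-1,3-benzodioxin-2-yl]phenyl}-7-methoxy-2-(4-methoxyphenyl)-4H-chromen-4-one (racemic) | C=C1OC(c2ccc(OCc3ccccc3)c(-c3c(OC)cc(OCc4ccccc4)c4c(=O)cc(-c5ccc(OC)cc5)oc34)c2)Oc2cc(OC)cc(OCc3ccccc3)c12 | intermediate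
16 | (2S)-5-(benzyloxy)-2-{4-(benzyloxy)-3-[5-(benzyloxy)-7-methoxy-2-(4-methoxyphenyl)-4-oxo-4H-chromen-8-yl]phenyl}-7-methoxy-2,3-dihydro-4H-chromen-4-one | COc1ccc(-c2cc(=O)c3c(OCc7ccccc7)cc(OC)c(-c4cc([C@@H]5CC(=O)c6c(OCc7ccccc7)cc(OC)cc6O5)ccc4OCc4ccccc4)c3o2)cc1 | intermediate
17 | (2S)-5-hydroxy-2-{4-hydroxy-3-[5-hydroxy-7-methoxy-2-(4-methoxyphenyl)-4-oxo-4H-chromen-8-yl]phenyl}-7-methoxy-2,3-dihydro-4H-chromen-4-one | COc1ccc(-c2cc(=O)c3c(O)cc(OC)c(-c4cc([C@@H]5CC(=O)c6c(O)cc(OC)cc6O5)ccc4O)c3o2)cc1 | target

**Totals**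

Total step count: 11.
Longest linear sequence: 8 steps (steps 4 to 11, from 3-bromo-4-hydroxybenzaldehyde 5); the flavone arm (steps 1 to 3) joins at step 9.

**Steps most likely to fail**

1. Step 10 (the step proposed as new). The ion pair may collapse without facial discrimination if the enol leaves the phosphate before C–C bond formation. The oxocarbenium ion may also be lost to hydrolysis or to intermolecular arylation. The flavone carbonyl may tie up the acid. The fallback uses known chemistry, sets out from 15 and comes back at 16. Compound 15 is hydrolysed with dilute aqueous HCl in THF into its two halves, 1-[2-(benzyloxy)-6-hydroxy-4-methoxyphenyl]ethan-1-one F1 and 4-(benzyloxy)-3-[5-(benzyloxy)-7-methoxy-2-(4-methoxyphenyl)-4-oxo-4H-chromen-8-yl]benzaldehyde F2. Claisen–Schmidt condensation of these (KOH, EtOH, rt) should give (E)-1-[2-(benzyloxy)-6-hydroxy-4-methoxyphenyl]-3-{4-(benzyloxy)-3-[5-(benzyloxy)-7-methoxy-2-(4-methoxyphenyl)-4-oxo-4H-chromen-8-yl]phenyl}prop-2-en-1-one F3. This 2'-hydroxychalcone is closed at the O1–C2 bond by catalytic asymmetric intramolecular oxa-Michael addition with 1-[3,5-bis(trifluoromethyl)phenyl]-3-(6'-methoxycinchonan-9-yl)thiourea (10 mol %; 9-epi-quinine or 9-epi-quinidine series, whichever gives the 2S flavanone) in toluene. The enantiomeric purity of 16 is then raised by crystallisation or chromatography on a chiral stationary phase.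

2. Step 9. The ortho-alkoxy boronate may protodeboronate before the slow coupling with the doubly ortho-substituted iodide. The exocyclic enol acetal may undergo Heck-type arylation or palladium-induced ionisation at 85 °C. The fallback moves the biaryl coupling ahead of the enol ether, sets out from 12 and comes back at 15. Miyaura borylation of lactone 12 (B2pin2, PdCl2(dppf), KOAc, 1,4-dioxane, 85 °C) should give 5-(benzyloxy)-2-[4-(benzyloxy)-3-(4,4,5,5-tetramethyl-1,3,2-dioxaborolan-2-yl)phenyl]-7-methoxy-4H-1,3-benzodioxin-4-one F4, which is isolated. Anhydrous Suzuki–Miyaura coupling with 4 (Pd(OAc)2, SPhos, anhydrous K3PO4, toluene, 90 °C) should give 5-(benzyloxy)-2-{4-(benzyloxy)-3-[5-(benzyloxy)-7-methoxy-2-(4-methoxyphenyl)-4-oxo-4H-chromen-8-yl]phenyl}-7-methoxy-4H-1,3-benzodioxin-4-one F5. Petasis methylenation with a limited amount of Cp2TiMe2 (1.5 equiv, toluene, 60 °C) then leads to 15. This relies on the acylal-type lactone carbonyl being more reactive than the cross-conjugated pyranone carbonyl shielded by the 5''-benzyloxy group, which is itself a risk.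

3. Step 5. The silyl-activated, electron-rich aldehyde may alkylate C3/C5 of the phloroglucinol ring. The acid may decarboxylate during silylation. The weakly nucleophilic aryl silyl ether may fail to close the acetal. The fallback activates the carboxyl group instead of the aldehyde, so that no benzylic cation is formed; it sets out from 7 and 6 and comes back at 10. Acid 7 is treated with SOCl2 (1.5 equiv) and 4-dimethylaminopyridine in 1,2-dimethoxyethane at 0 °C to give 2,4,6-trihydroxybenzoyl chloride F6, which is not isolated. In the presence of 6 (0 °C to rt) the phenol hemiacetal of the aldehyde is trapped by acyl transfer to give 10. This is the known acyl-activation route to 1,3-benzodioxin-4-ones from this acid and a carbonyl compound.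

**Further compounds**

F1 | step 10 | 1-[2-(benzyloxy)-6-hydroxy-4-methoxyphenyl]ethan-1-one | CC(=O)c1c(O)cc(OC)cc1OCc1ccccc1
F2 | step 10 | 4-(benzyloxy)-3-[5-(benzyloxy)-7-methoxy-2-(4-methoxyphenyl)-4-oxo-4H-chromen-8-yl]benzaldehyde | O=Cc1ccc(OCc2ccccc2)c(-c2c(OC)cc(OCc3ccccc3)c3c(=O)cc(-c4ccc(OC)cc4)oc23)c1
F3 | step 10 | (E)-1-[2-(benzyloxy)-6-hydroxy-4-methoxyphenyl]-3-{4-(benzyloxy)-3-[5-(benzyloxy)-7-methoxy-2-(4-methoxyphenyl)-4-oxo-4H-chromen-8-yl]phenyl}prop-2-en-1-one | O=C(/C=C/c1ccc(OCc2ccccc2)c(-c2c(OC)cc(OCc3ccccc3)c3c(=O)cc(-c4ccc(OC)cc4)oc23)c1)c1c(O)cc(OC)cc1OCc1ccccc1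
F4 | step 9 | 5-(benzyloxy)-2-[4-(benzyloxy)-3-(4,4,5,5-tetramethyl-1,3,2-dioxaborolan-2-yl)phenyl]-7-methoxy-4H-1,3-benzodioxin-4-one (racemic) | O=C1OC(c2ccc(OCc3ccccc3)c(B3OC(C)(C)C(C)(C)O3)c2)Oc2cc(OC)cc(OCc3ccccc3)c12
F5 | step 9 | 5-(benzyloxy)-2-{4-(benzyloxy)-3-[5-(benzyloxy)-7-methoxy-2-(4-methoxyphenyl)-4-oxo-4H-chromen-8-yl]phenyl}-7-methoxy-4H-1,3-benzodioxin-4-one (racemic) | O=C1OC(c2ccc(OCc3ccccc3)c(-c3c(OC)cc(OCc4ccccc4)c4c(=O)cc(-c5ccc(OC)cc5)oc34)c2)Oc2cc(OC)cc(OCc3ccccc3)c12
F6 | step 5 | 2,4,6-trihydroxybenzoyl chloride (formed in the flask) | O=C(Cl)c1c(O)cc(O)cc1O
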